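Whatever happens in this flask, the reagent lost equals target plus isomer of the product plus side product counted once.

    solid substrate ⇌ dissolved substrate, rate k1*(cs1 - [dissolved substrate]) while solid is left; crystals form when [dissolved substrate] > cs1 (cs1 = 28 mM, k1 = 4.2 × 10⁻⁴ /s)
    dissolved substrate + reagent → target (k2 = 0.32 /M/s)
    dissolved substrate + target → side product (k3 = 0.11 /M/s)
    target ⇌ isomer of the product (K4 = 1.3, k4 = 4.7 × 10⁻⁵ /s)

solid substrate 0.048 M; reagent 0.950 equiv; time 1.0 h

- percentages count the solid substrate that a species holds: one side product counts as two
- solid, in amounts per volume of the solution: solid substrate
- at the start none of the solid substrate is in solution
- run time (flask): 1.0 h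

1. the target standing at 1.0 h, as a percentage of the solid substrate charged
2. the change that raises the amount of target at 1.0 h, in percent of the solid substrate charged most ("none" if none brings more than 2 percentage points) (theta / gamma / beta / none)
3. amount of target at 1.0 h, in percent of the solid substrate charged, after beta

- theta: doubling the amount of reagent, all else as stated
- gamma: doubling the dissolution coefficient of step 1, all else as stated
- beta: doubling the solubility in step 1, all else as stated

The hunch was the feed from the solid; the reckoning here follows a ratio instead. Divide the rate of over-reaction by the rate of making target: dissolved substrate and time both drop out, and target over reagent remains, scaled by the two rate constants. The constant of making target over that of over-reaction is the crossover ratio, the target-to-reagent ratio at which over-reaction uses target as fast as it is made (the selectivity factor), 2.91.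

Followed from the start, this puts the crest of target at 54.3 % of the solid substrate charged, with reagent left at 18.7 % on the same scale. Reaching that crest takes 98.4 % of the solid, more than the 88.2 % that dissolution can deliver by the asked time into a solution kept empty. The reckoning therefore places this flask short of the crest at the asked time and treats the crest as a ceiling.

The isomer's forward half-life of 4.1 h is longer than the run, so it takes a small slice. With target averaging 0.5 of the crest, the reckoning commits to about 49.7 %. Gamma and beta speed the feed but do not change the crossover ratio, so the reckoning keeps beta near that figure. Theta raises the reagent term, so theta is the pick.

The forecast gives 48.5 %, 49 % after beta, and theta, holding that “doubling the reagent clearly wins by favouring step 2 over step 3”.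

The flask gives 48.6 %, and 48.7 % after beta. Theta adds 17 percentage points, gamma 0.16 points and beta 0.082 points, so the choice is theta. At the asked time, target stands at 1.76 times the reagent left, below the crossover ratio of 2.91, and over-reaction runs at 0.605 of the rate of making target. The same flask read at 40 min stands at 0.864 times, so over-reaction runs at 0.297 of that rate, with target at 40.2 % and side product at 11.8 %.

(The constants used here stand for no real mixture; no experiment stands behind them.)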